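Late in a run the useful count is how many half-lives of the electrophile fit into the time, and your hunch that more nucleophile carries a flask further can be put to that count at 25 h.

in all of them: electrophile 0.30 M
- spring: nucleophile 2.5 equiv; protic impurity 4 mM; run made earlier
- elm: nucleophile 3.80 equiv; protic impurity 6.00 mM; time 25 h
- ash: nucleophile 2.50 equiv; protic impurity 6.00 mM; time 25 h
- larch: nucleophile 5.60 equiv; protic impurity 6.00 mM; time 25 h

spring run (percent of the electrophile charged)

| time / h | electrophile / % | target / % |
|---|---|---|
| 0.417 | 97.6 | 2.6 |
| 0.833 | 95.3 | 4.3 |
| 1.33 | 92.1 | 6.1 |
| 2.50 | 87.6 | 10.1 |
| 5.00 | 76.1 | 15.5 |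

(scatter of a reading: 0.5 percentage points)

- no earlier run changes the charge of protic impurity; that part of a forecast is a guess

1. part of the electrophile that has reacted at the end, elm
2. part of the electrophile that has reacted at the end, ash
3. part of the electrophile that has reacted at the end, larch
4. what raising the equivalents of nucleophile from its lowest to its highest value here does to the part of the electrophile that has reacted (changes below 5 percentage points count as none) (it falls / it rises / no change)

The last spring reading, 76.1 % electrophile left at 5.00 h, gives the spring half-life, the time in which the electrophile halves at the spring charge of nucleophile: 12.7 h. This reading treats the loss as pseudo-first-order and carries the scatter of 0.5 percentage points. Ash has the same equivalents, so 25 h holds 1.97 half-lives, and 74.5 % has reacted by this count.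

Taking the rate as proportional to c(nucleophile), which is a guess, the half-life shrinks with the equivalents, to 8.35 h in elm and 5.66 h in larch. That gives 87.5 % and 95.3 % reacted. The protic impurity is hardly any of the nucleophile charged in ash, so the count sets it aside. These counts hold the half-life fixed while c(nucleophile) falls, so they are meant as upper figures.

The forecast gives 84 % for elm, 71 % for ash and 93 % for larch, with the verdict it rises. Each figure lies below the count, and the forecast warns that “one run cannot fix the order in nucleophile”.

The flasks give 80.0 % for elm, 63.0 % for ash and 92.0 % for larch, and the verdict is again it rises, by 29 points.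

    electrophile + nucleophile → acid set free + target (k = 2.20 × 10⁻⁵ L mol⁻¹ s⁻¹)
    nucleophile + protic impurity → quenched reagent (k = 0.0340 L mol⁻¹ s⁻¹)
    target ⇌ isomer of the product (K = 18.0, k = 4.50 × 10⁻⁵ s⁻¹)
    nucleophile + acid set free ⇌ protonated nucleophile, settled at all times (K = 10000 L mol⁻¹)

Ash ends below its forecast of 71 %, and its free nucleophile stands at 48.8 % of its charge, a loss twice the electrophile reacted. The electrophile of ash has gone through 1.44 halvings, against the 1.97 spring half-lives counted. With 1.40 equiv of nucleophile on the larch recipe, the spring half-life scales to 22.7 h, which predicts 46.6 % electrophile left, and that flask holds 59.3 % at 25.0 h.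

The data are simulated on assumed constants; the scatter is artificial.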